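**Plan**
1.  Retrosynthetic cuts: the C7 acetate, C7–C8 (aldol), the C10-bromo enone (back to a C10–C11 epoxide beside a C9 carbinol), C12–C13 (union of the ring with the C13–C20 chain) and C5=C6 (Wittig).
2.  Enabling feature: the cyclopentene ring C8–C12 carries oxygen on both C9 and C12, 1,4 to each other across C10=C11. The two carbons can trade oxidation level, so C12 can be the carbonyl of a chiral-pool 4-silyloxycyclopentenone while C9 waits as the silyl ether and C10=C11 is parked as an epoxide.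
3.  Forward order: (R)-4-silyloxycyclopentenone → all-cis epoxy ketone → (Z)-octenyl chain joined at C12 → C9 oxidised and the epoxide turned into the C10-bromo enone → aldol at C8 with the C1–C7 (Z)-enal → acetate.
4.  Stereochemistry: C9 (chiral pool) sets the epoxide face and both together set C12, after which C9 is erased. C12 then directs C8 and the Zimmerman–Traxler aldol sets C7. Both Z-alkenes are brought in intact, from (Z)-oct-2-en-1-ol and from a Z-selective Wittig reaction.
5.  Remark: atom numbers follow prostanoid numbering (C1 ester carbon, C8–C12 ring, C13–C20 octenyl chain).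

Key step: step 5

**Route**

Step 1
Reactants: 1 (R)-4-[(tert-butyldimethylsilyl)oxy]cyclopent-2-en-1-one
Product: 2 (1S,4R)-4-[(tert-butyldimethylsilyl)oxy]cyclopent-2-en-1-ol (cis)
Conditions: NaBH4, CeCl3·7H2O, MeOH, −78 to −40 °C
Reagents that add atoms: none
Why: Luche reduction gives clean 1,2-reduction of the enone, the hydride entering anti to the C4 silyloxy group so that the new carbinol centre is cis to it.

Step 2
Reactants: 2 (1S,4R)-4-[(tert-butyldimethylsilyl)oxy]cyclopent-2-en-1-ol
Product: 3 (1S,2S,3S,4R)-2,3-epoxy-4-[(tert-butyldimethylsilyl)oxy]cyclopentan-1-ol (OH, epoxide and OTBS all cis)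
Conditions: VO(acac)2 (cat.), t-BuOOH, CH2Cl2, 0 °C to rt
Reagents that add atoms: tert-butyl hydroperoxide, CC(C)(C)OO
Why: Hydroxyl-directed vanadium-catalysed epoxidation of the cyclic allylic alcohol delivers the oxygen syn to the free OH, so both new epoxide centres are cis to the OH and to the silyloxy group.

Step 3
Reactants: 3 (1S,2S,3S,4R)-2,3-epoxy-4-[(tert-butyldimethylsilyl)oxy]cyclopentan-1-ol
Product: 4 (2R,3S,4R)-2,3-epoxy-4-[(tert-butyldimethylsilyl)oxy]cyclopentan-1-one (epoxide cis to OTBS)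
Conditions: Dess–Martin periodinane, pyridine, CH2Cl2, 0 °C to rt
Reagents that add atoms: none
Why: Dess–Martin oxidation converts the secondary epoxy alcohol into the ketone under buffered, non-epimerising conditions that leave the epoxide and the β-silyloxy group untouched.

Step 4
Reactants: 5 (Z)-oct-2-en-1-ol
Product: 6 (Z)-1-chlorooct-2-ene
Conditions: PPh3, CCl4, reflux
Reagents that add atoms: carbon tetrachloride, ClC(Cl)(Cl)Cl
Why: Appel reaction, in which SN2 displacement on the alkoxyphosphonium ion should give the primary allylic chloride without allylic transposition or loss of the Z geometry.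

Step 5
Reactants: 4 (2R,3S,4R)-2,3-epoxy-4-[(tert-butyldimethylsilyl)oxy]cyclopentan-1-one; 6 (Z)-1-chlorooct-2-ene
Product: 8 (1S,2R,3S,4R)-2,3-epoxy-1-[(Z)-oct-2-en-1-yl]-4-[(tert-butyldimethylsilyl)oxy]cyclopentan-1-ol (octenyl trans to epoxide and OTBS), via (Z)-oct-2-enylbarium chloride 7 (not isolated)
Conditions: BaI2, lithium biphenylide (2 equiv), THF, rt; 6, −78 °C; then 4, THF, −78 °C; aq NH4Cl
Reagents that add atoms: none
Why: Two-electron reduction of the allylic chloride by activated barium gives the allylbarium species 7, which keeps its Z geometry at −78 °C and adds through its unsubstituted CH2 terminus to the ketone carbonyl in a 1,2-fashion. The closest known reaction type is the α-selective, geometry-retentive carbonyl allylation with allylic barium reagents, here a reductive union of two electrophilic carbons (the carbonyl carbon C12 and the CH2–Cl carbon C13) made possible by polarity reversal of the halide. No ring is closed. The new quaternary carbinol centre C12 is controlled by the bicyclic ketone: the epoxide oxygen on the adjacent carbon and the silyloxy group at C9 lie on the same face, so the reagent enters from the opposite face, which is also the Felkin–Anh trajectory anti to the α C–O bond, and the octenyl chain ends up trans to both. The step needs α- over γ-attack, carbonyl addition over epoxide opening or enolisation, retention of the Z double bond and one-sided facial attack; the low temperature and the hindered ketone secure the first three, and the saturated epoxy ketone (no enone, hence no 1,4-addition) with its one-sided shielding secures the rest.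

Step 6
Reactants: 8 (1S,2R,3S,4R)-2,3-epoxy-1-[(Z)-oct-2-en-1-yl]-4-[(tert-butyldimethylsilyl)oxy]cyclopentan-1-ol
Product: 9 (1S,3R,4R,5R)-4,5-epoxy-1-[(Z)-oct-2-en-1-yl]cyclopentane-1,3-diol
Conditions: TBAF, THF, 0 °C to rt; aq NH4Cl
Reagents that add atoms: none
Why: Fluoride-mediated desilylation frees the C9 hydroxyl, and because both oxygens are cis to the epoxide a Payne rearrangement (which needs a trans relationship) cannot intervene.

Step 7
Reactants: 9 (1S,3R,4R,5R)-4,5-epoxy-1-[(Z)-oct-2-en-1-yl]cyclopentane-1,3-diol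
Product: 10 (2S,3R,4S)-2,3-epoxy-4-hydroxy-4-[(Z)-oct-2-en-1-yl]cyclopentan-1-one
Conditions: Dess–Martin periodinane, pyridine, CH2Cl2, 0 °C to rt
Reagents that add atoms: none
Why: Dess–Martin oxidation takes the secondary C9 alcohol to the ketone while the tertiary C12 alcohol cannot react, which turns the epoxide into an α,β-epoxy ketone of the new carbonyl.

Step 8
Reactants: 10 (2S,3R,4S)-2,3-epoxy-4-hydroxy-4-[(Z)-oct-2-en-1-yl]cyclopentan-1-one
Product: 13 (S)-2-bromo-4-hydroxy-4-[(Z)-oct-2-en-1-yl]cyclopent-2-en-1-one, via bromohydrin 11 (not isolated), via mesylate 12 (not isolated)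
Conditions: LiBr, AcOH, THF, rt; then MsCl, Et3N, CH2Cl2, −20 to 0 °C
Reagents that add atoms: lithium bromide, [Li+].[Br-]
Why: Bromide should open the α,β-epoxy ketone by SN2 at the α-carbon C10 (C11 is neopentyl), after which the secondary C11 hydroxyl is mesylated selectively and lost by E1cB elimination through the acidic C10–H to give the α-bromo enone (epoxide opening followed by β-elimination), the C12 centre staying untouched.

Step 9
Reactants: 13 (S)-2-bromo-4-hydroxy-4-[(Z)-oct-2-en-1-yl]cyclopent-2-en-1-one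
Product: 14 (S)-2-bromo-4-[(Z)-oct-2-en-1-yl]-4-[(trimethylsilyl)oxy]cyclopent-2-en-1-one
Conditions: TMSCl, imidazole, DMF, 0 °C to rt
Reagents that add atoms: chlorotrimethylsilane, C[Si](C)(C)Cl
Why: Silylation of the tertiary alcohol as its trimethylsilyl ether prevents retro-aldol ring opening and alkoxide chemistry during the enolate step.

Step 10
Reactants: 15 (4-carboxybutyl)triphenylphosphonium bromide; 16 [(tert-butyldimethylsilyl)oxy]acetaldehyde
Product: 18 (Z)-7-[(tert-butyldimethylsilyl)oxy]hept-5-enoic acid, via phosphorus ylide carboxylate 17 (not isolated)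
Conditions: NaHMDS (2 equiv), THF, 0 °C; 16, −78 °C to rt; 1 M HCl to pH 4
Reagents that add atoms: none
Why: Wittig olefination with the non-stabilised ylide under lithium-free conditions should give the Z-alkene through the kinetically favoured cis-oxaphosphetane.

Step 11
Reactants: 18 (Z)-7-[(tert-butyldimethylsilyl)oxy]hept-5-enoic acid
Product: 20 methyl (Z)-7-hydroxyhept-5-enoate, via (Z)-7-hydroxyhept-5-enoic acid 19 (not isolated)
Conditions: TsOH·H2O (cat.), MeOH, rt
Reagents that add atoms: methanol, CO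
Why: Acid-catalysed methanolysis cleaves the primary silyl ether and the same acid effects Fischer esterification of the carboxylic acid.

Step 12
Reactants: 20 methyl (Z)-7-hydroxyhept-5-enoate
Product: 21 methyl (Z)-7-oxohept-5-enoate
Conditions: Dess–Martin periodinane, pyridine, CH2Cl2, 0 °C; used at once
Reagents that add atoms: none
Why: Dess–Martin oxidation of the primary allylic alcohol under pyridine buffering should give the Z-enal without acid- or base-induced Z-to-E isomerisation.

Step 13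
Reactants: 14 (S)-2-bromo-4-[(Z)-oct-2-en-1-yl]-4-[(trimethylsilyl)oxy]cyclopent-2-en-1-one; 21 methyl (Z)-7-oxohept-5-enoate
Product: 24 methyl (5Z,7S)-7-[(1R,2S)-4-bromo-2-hydroxy-2-[(Z)-oct-2-en-1-yl]-5-oxocyclopent-3-en-1-yl]-7-hydroxyhept-5-enoate, via lithium enolate 22 (not isolated), via TMS-protected aldol 23 (not isolated)
Conditions: LDA, THF, −78 °C; 21, −78 °C; AcOH quench; then citric acid (cat.), MeOH, 0 °C
Reagents that add atoms: none
Why: Directed aldol reaction in which kinetic deprotonation at C8 gives the ring (E)-enolate, which should add to the aldehyde through a Zimmerman–Traxler chair (anti aldol, sets C7) on the face carrying the slim O–SiMe3 group and away from the octenyl CH2 (sets C8 trans to the C13 chain), after which mild acid methanolysis removes the trimethylsilyl ether.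

Step 14
Reactants: 24 methyl (5Z,7S)-7-[(1R,2S)-4-bromo-2-hydroxy-2-[(Z)-oct-2-en-1-yl]-5-oxocyclopent-3-en-1-yl]-7-hydroxyhept-5-enoate
Product: 25 methyl (5Z,7S)-7-acetoxy-7-[(1R,2S)-4-bromo-2-hydroxy-2-[(Z)-oct-2-en-1-yl]-5-oxocyclopent-3-en-1-yl]hept-5-enoate (7-acetoxy-7,8-dihydrobromovulone I)
Conditions: Ac2O, pyridine, CH2Cl2, 0 °C to rt (no DMAP)
Reagents that add atoms: acetic anhydride, CC(=O)OC(C)=O
Why: Acetylation with acetic anhydride in pyridine should esterify the secondary allylic C7 alcohol chemoselectively, the hindered tertiary C12 alcohol staying free and the weak base avoiding β-elimination of the new acetate.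

**Compound list**
1 | (R)-4-[(tert-butyldimethylsilyl)oxy]cyclopent-2-en-1-one | O=C1C=C[C@H](O[Si](C)(C)C(C)(C)C)C1 | starting material
2 | (1S,4R)-4-[(tert-butyldimethylsilyl)oxy]cyclopent-2-en-1-ol (cis) | O[C@@H]1C=C[C@H](O[Si](C)(C)C(C)(C)C)C1 | intermediate
3 | (1S,2S,3S,4R)-2,3-epoxy-4-[(tert-butyldimethylsilyl)oxy]cyclopentan-1-ol (all cis) | O[C@@H]1[C@@H]2O[C@@H]2[C@H](O[Si](C)(C)C(C)(C)C)C1 | intermediate
4 | (2R,3S,4R)-2,3-epoxy-4-[(tert-butyldimethylsilyl)oxy]cyclopentan-1-one | O=C1[C@@H]2O[C@@H]2[C@H](O[Si](C)(C)C(C)(C)C)C1 | intermediate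
5 | (Z)-oct-2-en-1-ol | CCCCC/C=C\CO | starting material
6 | (Z)-1-chlorooct-2-ene | CCCCC/C=C\CCl | intermediate
7 | (Z)-oct-2-enylbarium chloride | CCCCC/C=C\C[Ba]Cl | intermediate
8 | (1S,2R,3S,4R)-2,3-epoxy-1-[(Z)-oct-2-en-1-yl]-4-[(tert-butyldimethylsilyl)oxy]cyclopentan-1-ol | CCCCC/C=C\C[C@@]1(O)[C@@H]2O[C@@H]2[C@H](O[Si](C)(C)C(C)(C)C)C1 | intermediate
9 | (1S,3R,4R,5R)-4,5-epoxy-1-[(Z)-oct-2-en-1-yl]cyclopentane-1,3-diol | CCCCC/C=C\C[C@@]1(O)[C@@H]2O[C@@H]2[C@H](O)C1 | intermediate
10 | (2S,3R,4S)-2,3-epoxy-4-hydroxy-4-[(Z)-oct-2-en-1-yl]cyclopentan-1-one | CCCCC/C=C\C[C@@]1(O)[C@@H]2O[C@@H]2C(=O)C1 | intermediate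
11 | (2R,3S,4S)-2-bromo-3,4-dihydroxy-4-[(Z)-oct-2-en-1-yl]cyclopentan-1-one (bromohydrin) | CCCCC/C=C\C[C@@]1(O)[C@H](O)[C@@H](Br)C(=O)C1 | intermediate
12 | (2R,3S,4S)-2-bromo-4-hydroxy-3-(methanesulfonyloxy)-4-[(Z)-oct-2-en-1-yl]cyclopentan-1-one (mesylate) | CCCCC/C=C\C[C@@]1(O)[C@H](OS(C)(=O)=O)[C@@H](Br)C(=O)C1 | intermediate
13 | (S)-2-bromo-4-hydroxy-4-[(Z)-oct-2-en-1-yl]cyclopent-2-en-1-one | CCCCC/C=C\C[C@@]1(O)C=C(Br)C(=O)C1 | intermediate
14 | (S)-2-bromo-4-[(Z)-oct-2-en-1-yl]-4-[(trimethylsilyl)oxy]cyclopent-2-en-1-one | CCCCC/C=C\C[C@@]1(O[Si](C)(C)C)C=C(Br)C(=O)C1 | intermediate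
15 | (4-carboxybutyl)triphenylphosphonium bromide | OC(=O)CCCC[P+](c1ccccc1)(c1ccccc1)c1ccccc1.[Br-] | starting material
16 | [(tert-butyldimethylsilyl)oxy]acetaldehyde | O=CCO[Si](C)(C)C(C)(C)C | starting material
17 | sodium 5-(triphenylphosphoranylidene)pentanoate (ylide carboxylate) | [Na+].[O-]C(=O)CCCC=P(c1ccccc1)(c1ccccc1)c1ccccc1 | intermediate
18 | (Z)-7-[(tert-butyldimethylsilyl)oxy]hept-5-enoic acid | OC(=O)CCC/C=C\CO[Si](C)(C)C(C)(C)C | intermediate
19 | (Z)-7-hydroxyhept-5-enoic acid | OC(=O)CCC/C=C\CO | intermediate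
20 | methyl (Z)-7-hydroxyhept-5-enoate | COC(=O)CCC/C=C\CO | intermediate
21 | methyl (Z)-7-oxohept-5-enoate | COC(=O)CCC/C=C\C=O | intermediate
22 | lithium C8–C9 enolate of 14 | CCCCC/C=C\C[C@@]1(O[Si](C)(C)C)C=C(Br)C(O[Li])=C1 | intermediate
23 | methyl (5Z,7S)-7-[(1R,2S)-4-bromo-2-[(Z)-oct-2-en-1-yl]-5-oxo-2-[(trimethylsilyl)oxy]cyclopent-3-en-1-yl]-7-hydroxyhept-5-enoate | CCCCC/C=C\C[C@@]1(O[Si](C)(C)C)C=C(Br)C(=O)[C@@H]1[C@H](/C=C\CCCC(=O)OC)O | intermediate
24 | methyl (5Z,7S)-7-[(1R,2S)-4-bromo-2-hydroxy-2-[(Z)-oct-2-en-1-yl]-5-oxocyclopent-3-en-1-yl]-7-hydroxyhept-5-enoate | CCCCC/C=C\C[C@@]1(O)C=C(Br)C(=O)[C@@H]1[C@H](/C=C\CCCC(=O)OC)O | intermediate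
25 | methyl (5Z,7S)-7-acetoxy-7-[(1R,2S)-4-bromo-2-hydroxy-2-[(Z)-oct-2-en-1-yl]-5-oxocyclopent-3-en-1-yl]hept-5-enoate | CCCCC/C=C\C[C@@]1(O)C=C(Br)C(=O)[C@@H]1[C@H](/C=C\CCCC(=O)OC)OC(C)=O | target

**Count**
Total steps: 14. Longest linear sequence: 10 steps (1 → 2 → 3 → 4 → 8 → 9 → 10 → 13 → 14 → 24 → 25).

**Steps most likely to fail**

Step 5. What may go wrong: electron transfer from the strongly reducing barium species to the epoxy ketone (reductive epoxide opening), enolisation with β-elimination of the silyloxy group, or warming of the allylbarium species with loss of Z geometry and γ-attack. The fallback sets out from 4 and returns at 8. Oct-2-yn-1-ol is converted with methyl chloroformate and pyridine into methyl oct-2-yn-1-yl carbonate F1. Copper-catalysed SN2′ borylation (CuCl, Xantphos, KOtBu cat., B2pin2, THF) then gives 4,4,5,5-tetramethyl-2-(octa-1,2-dien-3-yl)-1,3,2-dioxaborolane F2. This neutral allenylboronate should add to 4 through a closed six-membered SE2′ transition state (toluene, 60 °C), again from the face opposite to epoxide and silyl ether, to give (1S,2R,3S,4R)-2,3-epoxy-1-(oct-2-yn-1-yl)-4-[(tert-butyldimethylsilyl)oxy]cyclopentan-1-ol F3. Lindlar semi-hydrogenation (Pd/CaCO3/Pb, quinoline, H2) then gives 8.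

Step 13. What may go wrong: low anti/syn selectivity in the chair transition state (C7), β-elimination of the silyloxy group from the enolate, or Z-to-E isomerisation of the enal before it is consumed. The fallback sets out from 14 and 21 and returns at 25. The aldol and desilylation also give the C7 epimer methyl (5Z,7R)-7-[(1R,2S)-4-bromo-2-hydroxy-2-[(Z)-oct-2-en-1-yl]-5-oxocyclopent-3-en-1-yl]-7-hydroxyhept-5-enoate F4, which is separated and esterified with inversion under Mitsunobu conditions (PPh3, DIAD, AcOH, toluene, 0 °C). The secondary allylic carbinol is inverted and acetylated in one operation and the tertiary alcohol does not react, so both aldol epimers converge on 25.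

Step 8. What may go wrong: acid-promoted loss of the tertiary C12 hydroxyl (dehydration towards C8) in competition with the wanted elimination, or partial opening of the epoxide at C11. The fallback sets out from 10 and returns at 14. The tertiary alcohol is silylated first (TMSCl, imidazole, DMF) to give (2S,3R,4S)-2,3-epoxy-4-[(Z)-oct-2-en-1-yl]-4-[(trimethylsilyl)oxy]cyclopentan-1-one F5. Aprotic Lewis-acid opening with MgBr2·OEt2 (Et2O, −20 °C) gives (2R,3S,4S)-2-bromo-3-hydroxy-4-[(Z)-oct-2-en-1-yl]-4-[(trimethylsilyl)oxy]cyclopentan-1-one F6. Mesylation (MsCl, Et3N) gives (2R,3S,4S)-2-bromo-3-(methanesulfonyloxy)-4-[(Z)-oct-2-en-1-yl]-4-[(trimethylsilyl)oxy]cyclopentan-1-one F7, and elimination in the same flask gives 14. Only the C11 oxygen can then leave, and step 9 is no longer needed.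

**Further compounds**
F1 | step 5 | methyl oct-2-yn-1-yl carbonate | CCCCCC#CCOC(=O)OC
F2 | step 5 | 4,4,5,5-tetramethyl-2-(octa-1,2-dien-3-yl)-1,3,2-dioxaborolane | CCCCCC(=C=C)B1OC(C)(C)C(C)(C)O1
F3 | step 5 | (1S,2R,3S,4R)-2,3-epoxy-1-(oct-2-yn-1-yl)-4-[(tert-butyldimethylsilyl)oxy]cyclopentan-1-ol | CCCCCC#CC[C@@]1(O)[C@@H]2O[C@@H]2[C@H](O[Si](C)(C)C(C)(C)C)C1
F4 | step 13 | methyl (5Z,7R)-7-[(1R,2S)-4-bromo-2-hydroxy-2-[(Z)-oct-2-en-1-yl]-5-oxocyclopent-3-en-1-yl]-7-hydroxyhept-5-enoate | CCCCC/C=C\C[C@@]1(O)C=C(Br)C(=O)[C@@H]1[C@@H](/C=C\CCCC(=O)OC)O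
F5 | step 8 | (2S,3R,4S)-2,3-epoxy-4-[(Z)-oct-2-en-1-yl]-4-[(trimethylsilyl)oxy]cyclopentan-1-one | CCCCC/C=C\C[C@@]1(O[Si](C)(C)C)[C@@H]2O[C@@H]2C(=O)C1
F6 | step 8 | (2R,3S,4S)-2-bromo-3-hydroxy-4-[(Z)-oct-2-en-1-yl]-4-[(trimethylsilyl)oxy]cyclopentan-1-one | CCCCC/C=C\C[C@@]1(O[Si](C)(C)C)[C@H](O)[C@@H](Br)C(=O)C1
F7 | step 8 | (2R,3S,4S)-2-bromo-3-(methanesulfonyloxy)-4-[(Z)-oct-2-en-1-yl]-4-[(trimethylsilyl)oxy]cyclopentan-1-one | CCCCC/C=C\C[C@@]1(O[Si](C)(C)C)[C@H](OS(C)(=O)=O)[C@@H](Br)C(=O)C1
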